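The synthesis rests on cutting the oxirane at its CH2 group. This carbon (C3 of the three-membered ring) lies between the quaternary benzylic carbon C2 and the ring oxygen, so a single one-carbon donor delivered to the carbonyl carbon of an aryl ketone can supply both of its ring bonds. The key step, a LaLi3(binaphthoxide)3-catalysed sulfoxonium-ylide methylene transfer, thus forms C2–C3 and C3–O, closes the ring and sets the only stereocentre in one operation. Its precursor is the 2-(silyloxyacetyl)aryl tiglate: the phenol already bears its final ester, because a free phenol beside the oxirane would close to a dihydrobenzofuranol, and the primary oxygen is held as a TBS ether.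

Key step: step 7

Assumption: the sense of induction established for aryl methyl ketones is taken to hold with CH2OTBS in the place of methyl, which points to the (R)-binaphthoxide complex for the (R)-oxirane; if the first run shows the opposite sense, the (S)-ligand is used and nothing else changes.

Step 1
Reactants: 1 4-methoxy-3-methylphenol
Product: 2 2-bromo-4-methoxy-5-methylphenol
Conditions: NBS (1.0 equiv), CH2Cl2, 0 °C, dark
Reagents that add atoms: N-bromosuccinimide, O=C1CCC(=O)N1Br
Why: Electrophilic aromatic bromination: the free hydroxyl is the strongest activating group and its para position is taken by OMe, so bromine should enter the ortho carbon that is also para to the methyl group, the other ortho carbon being squeezed between OH and CH3.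

Step 2
Reactants: 3 methyl glycolate
Product: 4 methyl 2-(tert-butyldimethylsilyloxy)acetate
Conditions: TBSCl (1.1 equiv), imidazole (2 equiv), DMF, 0 °C → rt
Reagents that add atoms: tert-butyldimethylsilyl chloride, CC(C)(C)[Si](C)(C)Cl
Why: Imidazole-promoted silylation of the primary alcohol (silyl ether formation), to which the methyl ester is inert.

Step 3
Reactants: 4 methyl 2-(tert-butyldimethylsilyloxy)acetate
Product: 5 2-(tert-butyldimethylsilyloxy)-N-methoxy-N-methylacetamide
Conditions: MeNH(OMe)·HCl (1.5 equiv), iPrMgCl (3.0 equiv), THF, −20 → −5 °C; aq NH4Cl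
Reagents that add atoms: N,O-dimethylhydroxylamine hydrochloride, CNOC.Cl
Why: Weinreb amide formation by aminolysis of the methyl ester with the chloromagnesium amide made in the flask from the amine hydrochloride and iPrMgCl, which at this temperature acts only as a base and leaves the silyl ether alone.

Step 4
Reactants: 2 2-bromo-4-methoxy-5-methylphenol; 5 2-(tert-butyldimethylsilyloxy)-N-methoxy-N-methylacetamide
Product: 8 2-(tert-butyldimethylsilyloxy)-1-(2-hydroxy-5-methoxy-4-methylphenyl)ethan-1-one, via lithium 2-lithioaryloxide 6 (not isolated), via dilithium tetrahedral adduct 7 (not isolated)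
Conditions: 2, n-BuLi (2.05 equiv), THF, −78 → −20 °C; then 5 (0.85 equiv), −78 → −20 °C; aq NH4Cl
Reagents that add atoms: none
Why: Weinreb ketone synthesis: phenol deprotonation and bromine–lithium exchange give the ortho-lithiated phenoxide 6, which adds once to the amide because the chelated adduct 7 collapses to the ketone only on aqueous quench, so the phenol needs no protecting group.

Step 5
Reactants: 8 2-(tert-butyldimethylsilyloxy)-1-(2-hydroxy-5-methoxy-4-methylphenyl)ethan-1-one; 9 tigloyl chloride [(E)-2-methylbut-2-enoyl chloride]
Product: 10 2-[2-(tert-butyldimethylsilyloxy)acetyl]-4-methoxy-5-methylphenyl (E)-2-methylbut-2-enoate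
Conditions: 9 (1.3 equiv), pyridine (3 equiv), DMAP (0.1 equiv), CH2Cl2, 0 °C → rt
Reagents that add atoms: none
Why: DMAP-catalysed esterification of the phenol with an acid chloride; pyridine is too weak a base to enolise the α-silyloxy ketone or to turn the acid chloride into a vinylketene, so the (E)-alkene and the ketone should stay as they are.

Step 6
Reactants: 11 trimethylsulfoxonium iodide
Product: 12 dimethylsulfoxonium methylide (filtered and titrated THF solution)
Conditions: NaH (0.95 equiv), THF, reflux; filtered under Ar
Reagents that add atoms: none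
Why: Deprotonation of the sulfoxonium salt with NaH (preparation of the Corey–Chaykovsky ylide); a slight deficit of hydride and filtration should leave a solution free of excess base that can be dosed accurately.

Step 7
Reactants: 10 2-[2-(tert-butyldimethylsilyloxy)acetyl]-4-methoxy-5-methylphenyl (E)-2-methylbut-2-enoate; 12 dimethylsulfoxonium methylide
Product: 14 2-[(2R)-2-(tert-butyldimethylsilyloxymethyl)oxiran-2-yl]-4-methoxy-5-methylphenyl (E)-2-methylbut-2-enoate, via sulfoxonium betaine 13 (not isolated)
Conditions: LaLi3[(R)-binaphthoxide]3 (5 mol %; from La(OiPr)3, (R)-BINOL, n-BuLi), (2,4,6-(MeO)3C6H2)3P=O (5 mol %), 5 Å MS, THF, rt; 12 (1.2 equiv) added slowly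
Reagents that add atoms: none
Why: The ylide carbon adds to the Re face (O > CH2OTBS > aryl) of the catalyst-bound ketone carbonyl to give the alkoxide betaine 13, whose oxygen then expels dimethyl sulfoxide from the neighbouring CH2–S carbon. The closest known reaction type is the catalytic asymmetric Corey–Chaykovsky epoxidation of aryl methyl ketones with this LaLi3(binaphthoxide)3/phosphine oxide system, to which an aryl silyloxymethyl ketone belongs as a further member of the same substrate class. The oxirane closes by an irreversible 3-exo-tet SN2 displacement at the primary carbon, so the quaternary centre created in the addition is not touched again. That centre is under catalyst control: the chiral binaphthoxide pocket around the Lewis-acidic trivalent lanthanum, which binds the carbonyl oxygen while a lithium aryloxide site brings up the ylide, tells the ortho-substituted aryl group from the CH2OTBS arm, which sits where methyl does in the parent cases. The step needs chemoselectivity for the ketone over the aryl tiglate and no enolisation; the ketone is the carbonyl that the oxophilic catalyst activates, the tiglate is α-branched and cross-conjugated and therefore slow in both acyl substitution and conjugate cyclopropanation, and the weakly basic stabilised ylide is dosed slowly so that its free concentration stays low.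

Step 8
Reactants: 14 2-[(2R)-2-(tert-butyldimethylsilyloxymethyl)oxiran-2-yl]-4-methoxy-5-methylphenyl (E)-2-methylbut-2-enoate
Product: 15 2-[(2S)-2-(hydroxymethyl)oxiran-2-yl]-4-methoxy-5-methylphenyl (E)-2-methylbut-2-enoate
Conditions: TBAF (1.5 equiv), AcOH (1.5 equiv), THF, 0 °C → rt
Reagents that add atoms: none
Why: Fluoride-induced desilylation driven by Si–F bond formation; acetic acid protonates the primary alkoxide as it is released, which should suppress tigloyl transfer from the phenol, phenoxide attack on the oxirane and the Payne rearrangement (degenerate here, returning the same enantiomer in any case), and the descriptor changes to S only because the CIP priorities change.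

Step 9
Reactants: 15 2-[(2S)-2-(hydroxymethyl)oxiran-2-yl]-4-methoxy-5-methylphenyl (E)-2-methylbut-2-enoate; 16 isobutyric anhydride
Product: 17 2-[(2R)-2-(isobutyryloxymethyl)oxiran-2-yl]-4-methoxy-5-methylphenyl (E)-2-methylbut-2-enoate
Conditions: 16 (1.5 equiv), pyridine (3 equiv), DMAP (0.1 equiv), CH2Cl2, 0 °C
Reagents that add atoms: none
Why: DMAP-catalysed acylation of the primary alcohol with an anhydride under mildly basic conditions; no HCl is generated, so the acid-sensitive benzylic oxirane and its stereocentre should be untouched, and the descriptor returns to R by priority change alone.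

Compound list
1 | 4-methoxy-3-methylphenol | COc1ccc(O)cc1C | starting material
2 | 2-bromo-4-methoxy-5-methylphenol | COc1cc(Br)c(O)cc1C | intermediate
3 | methyl glycolate | COC(=O)CO | starting material
4 | methyl 2-(tert-butyldimethylsilyloxy)acetate | COC(=O)CO[Si](C)(C)C(C)(C)C | intermediate
5 | 2-(tert-butyldimethylsilyloxy)-N-methoxy-N-methylacetamide | CON(C)C(=O)CO[Si](C)(C)C(C)(C)C | intermediate
6 | lithium 2-lithio-4-methoxy-5-methylphenoxide | [Li]Oc1cc(C)c(OC)cc1[Li] | intermediate
7 | dilithium tetrahedral adduct of 6 and 5 (racemic at the new carbon, lost on quench) | CON(C)C(O[Li])(CO[Si](C)(C)C(C)(C)C)c1cc(OC)c(C)cc1O[Li] | intermediate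
8 | 2-(tert-butyldimethylsilyloxy)-1-(2-hydroxy-5-methoxy-4-methylphenyl)ethan-1-one | COc1cc(C(=O)CO[Si](C)(C)C(C)(C)C)c(O)cc1C | intermediate
9 | tigloyl chloride, (E)-2-methylbut-2-enoyl chloride | C/C=C(\C)C(Cl)=O | starting material
10 | 2-[2-(tert-butyldimethylsilyloxy)acetyl]-4-methoxy-5-methylphenyl (E)-2-methylbut-2-enoate | C/C=C(\C)C(=O)Oc1cc(C)c(OC)cc1C(=O)CO[Si](C)(C)C(C)(C)C | intermediate
11 | trimethylsulfoxonium iodide | C[S+](C)(C)=O.[I-] | starting material
12 | dimethylsulfoxonium methylide | C[S+](C)(=O)[CH2-] | intermediate
13 | 2-[(2S)-1-(tert-butyldimethylsilyloxy)-3-(dimethyloxosulfonio)-2-oxidopropan-2-yl]-4-methoxy-5-methylphenyl (E)-2-methylbut-2-enoate (betaine) | C/C=C(\C)C(=O)Oc1cc(C)c(OC)cc1[C@]([O-])(CO[Si](C)(C)C(C)(C)C)C[S+](C)(C)=O | intermediate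
14 | 2-[(2R)-2-(tert-butyldimethylsilyloxymethyl)oxiran-2-yl]-4-methoxy-5-methylphenyl (E)-2-methylbut-2-enoate | C/C=C(\C)C(=O)Oc1cc(C)c(OC)cc1[C@]1(CO[Si](C)(C)C(C)(C)C)CO1 | intermediate
15 | 2-[(2S)-2-(hydroxymethyl)oxiran-2-yl]-4-methoxy-5-methylphenyl (E)-2-methylbut-2-enoate (same spatial arrangement as 14) | C/C=C(\C)C(=O)Oc1cc(C)c(OC)cc1[C@]1(CO)CO1 | intermediate
16 | isobutyric anhydride | CC(C)C(=O)OC(=O)C(C)C | starting material
17 | 2-[(2R)-2-(isobutyryloxymethyl)oxiran-2-yl]-4-methoxy-5-methylphenyl (E)-2-methylbut-2-enoate | C/C=C(\C)C(=O)Oc1cc(C)c(OC)cc1[C@]1(COC(=O)C(C)C)CO1 | target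

Total step count: 9. Longest linear sequence: 7 steps (3 → 4 → 5 → 8 → 10 → 14 → 15 → 17).

Steps most likely to fail

Step 7. Enantioface discrimination may be insufficient because CH2OTBS is much larger than methyl. The ylide may also be consumed by acyl transfer from the aryl ester, by enolisation followed by an O-to-C acyl shift (Baker–Venkataraman), or by conjugate addition to the tiglate. The fallback uses no sulfur ylide and sets out from 10. Takai–Lombardo methylenation (CH2Br2, Zn, TiCl4, THF/CH2Cl2, 0 °C → rt), which is non-basic and selective for ketones over esters, should give 2-[3-(tert-butyldimethylsilyloxy)prop-1-en-2-yl]-4-methoxy-5-methylphenyl (E)-2-methylbut-2-enoate F1. Desilylation with HF·pyridine in THF/pyridine at 0 °C, harmless at this stage because no oxirane is present, should give the allylic alcohol 2-(3-hydroxyprop-1-en-2-yl)-4-methoxy-5-methylphenyl (E)-2-methylbut-2-enoate F2. Sharpless asymmetric epoxidation of F2 (Ti(OiPr)4, (2R,3R)-(+)-diisopropyl tartrate, t-BuOOH, 4 Å MS, CH2Cl2, −20 °C) should then deliver oxygen to the face that gives the (S)-epoxy alcohol, so the route is rejoined at 15 and finishes with step 9.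

Step 8. The liberated primary alkoxide may take over the tigloyl group from the phenol oxygen, after which the phenoxide opens the oxirane in a 5-exo mode, or fluoride and adventitious acid may open the benzylic oxirane. The fallback replaces the silyl ether by an ether that is removed oxidatively, with neither fluoride nor an alkoxide; it sets out from 3 and draws on 6, 9 and 12 of the main route. Methyl glycolate 3 is etherified with 4-methoxybenzyl trichloroacetimidate and catalytic camphorsulfonic acid (CH2Cl2, rt) to methyl 2-(4-methoxybenzyloxy)acetate F3. This is converted as in step 3 into N-methoxy-2-(4-methoxybenzyloxy)-N-methylacetamide F4. Addition of the dianion 6 as in step 4 passes through the corresponding dilithium tetrahedral adduct F5 and should give 1-(2-hydroxy-5-methoxy-4-methylphenyl)-2-(4-methoxybenzyloxy)ethan-1-one F6. Tigloylation with 9 as in step 5 gives 4-methoxy-2-[2-(4-methoxybenzyloxy)acetyl]-5-methylphenyl (E)-2-methylbut-2-enoate F7. The methylene transfer of step 7 with 12 then passes through the corresponding sulfoxonium betaine F8 to 4-methoxy-2-[(2R)-2-(4-methoxybenzyloxymethyl)oxiran-2-yl]-5-methylphenyl (E)-2-methylbut-2-enoate F9. DDQ in CH2Cl2/pH 7 buffer at 0 °C should cleave the benzylic ether under neutral conditions and return to 15.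

Step 4. Bromine–lithium exchange on the electron-rich lithium phenoxide may be incomplete, the aryllithium may be butylated by the 1-bromobutane formed beside it, or the amide may be enolised instead of attacked. The fallback replaces the unprotected dianion by a protected monoanion and sets out from 2. Benzylation (BnBr, K2CO3, acetone, reflux) gives 1-(benzyloxy)-2-bromo-4-methoxy-5-methylbenzene F10. Exchange with one equivalent of n-BuLi (THF, −78 °C) gives [2-(benzyloxy)-5-methoxy-4-methylphenyl]lithium F11, which adds to 5 through the lithium tetrahedral adduct F12 to give 1-[2-(benzyloxy)-5-methoxy-4-methylphenyl]-2-(tert-butyldimethylsilyloxy)ethan-1-one F13. Hydrogenolysis (H2, Pd/C, EtOAc, rt), stopped once the aryl benzyl ether is gone, should return to 8.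

Further compounds
F1 | step 7 | 2-[3-(tert-butyldimethylsilyloxy)prop-1-en-2-yl]-4-methoxy-5-methylphenyl (E)-2-methylbut-2-enoate | C/C=C(\C)C(=O)Oc1cc(C)c(OC)cc1C(=C)CO[Si](C)(C)C(C)(C)C
F2 | step 7 | 2-(3-hydroxyprop-1-en-2-yl)-4-methoxy-5-methylphenyl (E)-2-methylbut-2-enoate | C/C=C(\C)C(=O)Oc1cc(C)c(OC)cc1C(=C)CO
F3 | step 8 | methyl 2-(4-methoxybenzyloxy)acetate | COC(=O)COCc1ccc(OC)cc1
F4 | step 8 | N-methoxy-2-(4-methoxybenzyloxy)-N-methylacetamide | CON(C)C(=O)COCc1ccc(OC)cc1
F5 | step 8 | dilithium tetrahedral adduct of 6 and F4 (not isolated) | CON(C)C(O[Li])(COCc1ccc(OC)cc1)c1cc(OC)c(C)cc1O[Li]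
F6 | step 8 | 1-(2-hydroxy-5-methoxy-4-methylphenyl)-2-(4-methoxybenzyloxy)ethan-1-one | COc1ccc(COCC(=O)c2cc(OC)c(C)cc2O)cc1
F7 | step 8 | 4-methoxy-2-[2-(4-methoxybenzyloxy)acetyl]-5-methylphenyl (E)-2-methylbut-2-enoate | C/C=C(\C)C(=O)Oc1cc(C)c(OC)cc1C(=O)COCc1ccc(OC)cc1
F8 | step 8 | 2-[(2S)-3-(dimethyloxosulfonio)-1-(4-methoxybenzyloxy)-2-oxidopropan-2-yl]-4-methoxy-5-methylphenyl (E)-2-methylbut-2-enoate (betaine, not isolated) | C/C=C(\C)C(=O)Oc1cc(C)c(OC)cc1[C@]([O-])(COCc1ccc(OC)cc1)C[S+](C)(C)=O
F9 | step 8 | 4-methoxy-2-[(2R)-2-(4-methoxybenzyloxymethyl)oxiran-2-yl]-5-methylphenyl (E)-2-methylbut-2-enoate | C/C=C(\C)C(=O)Oc1cc(C)c(OC)cc1[C@]1(COCc2ccc(OC)cc2)CO1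
F10 | step 4 | 1-(benzyloxy)-2-bromo-4-methoxy-5-methylbenzene | COc1cc(Br)c(OCc2ccccc2)cc1C
F11 | step 4 | [2-(benzyloxy)-5-methoxy-4-methylphenyl]lithium (not isolated) | COc1cc([Li])c(OCc2ccccc2)cc1C
F12 | step 4 | lithium tetrahedral adduct of F11 and 5 (not isolated) | CON(C)C(O[Li])(CO[Si](C)(C)C(C)(C)C)c1cc(OC)c(C)cc1OCc1ccccc1
F13 | step 4 | 1-[2-(benzyloxy)-5-methoxy-4-methylphenyl]-2-(tert-butyldimethylsilyloxy)ethan-1-one | COc1cc(C(=O)CO[Si](C)(C)C(C)(C)C)c(OCc2ccccc2)cc1C
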